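**Assumption:** the target SMILES is the centrosymmetric meso compound (one half 1R,3R,9S,9aS, the other 1'S,3'S,9'R,9a'R; quinolizidine numbering C1–C4, N5, C6–C9, C9a), so only relative configuration has to be controlled and achiral reagents suffice.

## Retrosynthetic overview

1. Petrosin A ⇐ base equilibration (C1, C3, C9a) of the perhydro bis-quinolizidinone ⇐ alcohol oxidation ⇐ exhaustive hydrogenation of a macrocyclic bis(3,4-dihydro-2H-quinolizin-2-one).
2. Key disconnection: both ketone rings (N–C4 and C1–C2 bonds) are cut back to intact pyridines, i.e. a double dearomative annulation of a macrocyclic bis(2-alkylpyridine) with two methacryloyl units.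
3. The 16-membered carbocycle ⇐ head-to-tail Sonogashira cyclodimerisation of a 3-bromo-2-(hex-5-ynyl)pyridine ⇐ lateral alkylation of 3-bromo-2-methylpyridine.
4. Ring order: pyridine rings (bought) → 16-membered ring → the two ketone rings (pyridines dearomatised) → saturation of the pyridine-derived rings.
5. Stereochemistry: C9/C9' are fixed in the hydrogenation; C1, C3 and C9a are set thermodynamically; the meso isomer is separated from the C2-symmetric diastereomer.

## Route

Step 1
Reactants: 1 3-bromo-2-methylpyridine; 2 (5-iodopent-1-yn-1-yl)trimethylsilane
Product: 4 3-bromo-2-[6-(trimethylsilyl)hex-5-yn-1-yl]pyridine, via (3-bromopyridin-2-yl)methyllithium 3 (not isolated)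
Conditions: LDA (1.05 equiv), THF, −78 °C, 30 min; then 2, −78 → −20 °C
Reagents that add atoms: (5-iodopent-1-yn-1-yl)trimethylsilane 2, C[Si](C)(C)C#CCCCI
Why: Lateral lithiation of the 2-methyl group (the aza-benzylic C–H is the most acidic site and LDA does not exchange the aryl bromide) followed by SN2 alkylation with the primary iodide; no stereocentre is formed.

Step 2
Reactants: 4 3-bromo-2-[6-(trimethylsilyl)hex-5-yn-1-yl]pyridine (two molecules)
Product: 7 macrocyclic bis-pyridine diyne (16-membered head-to-tail cyclodimer; C3 of each pyridine joined through C≡C–(CH2)4 to C2 of the other), via 3-bromo-2-(hex-5-yn-1-yl)pyridine 5 (not isolated), via linear bromo-alkyne dimer 6 (not isolated)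
Conditions: PdCl2(PPh3)2 (10 mol %), CuI (10 mol %), CsF (3 equiv), Et3N/DMF, trace H2O, 80 °C, Ar; 4 added by syringe pump over 24 h (final 2 mM)
Reagents that add atoms: none
Why: Sonogashira coupling with fluoride-triggered in situ desilylation (sila-Sonogashira) can only join the monomers head to tail, the monomer cannot close on itself because that would require a pyridine-fused cyclooctyne, and the slow release of free alkyne under pseudo-high dilution lets linear dimer 6 close the strain-free 16-membered ring; no stereocentre is formed.

Step 3
Reactants: 7 macrocyclic bis-pyridine diyne; 8 N-methoxy-N-methylmethacrylamide (2.5 equiv)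
Product: 12 macrocyclic bis(3-methyl-3,4-dihydro-2H-quinolizin-2-one) diyne (bis-anhydrobase), via dilithio macrocycle 9 (not isolated), via bis(lithium hemiaminal) adduct 10 (not isolated), via bis(isopropenyl ketone) 11 (not isolated)
Conditions: LDA (2.2 equiv), THF, −78 °C; 8, −78 °C, 1 h; AcOH (2.2 equiv)/MeOH quench, then 50 °C, 3 h
Reagents that add atoms: N-methoxy-N-methylmethacrylamide 8, CON(C)C(=O)C(C)=C
Why: Proposed new method: double lateral lithiation and Weinreb-amide acylation (the ketone is released only on quench, so no over-addition) gives the 2-pyridylmethyl isopropenyl ketone 11, whose pyridine nitrogen adds 6-endo-trig to the enone terminus and whose C1–H-acidic pyridinium then loses its proton, so that each pyridine is dearomatised to a push–pull 2-alkylidene-1,2-dihydropyridine while the ketone ring (N, C4, C3, C2, C1, C9a) is closed, the closest known reaction types being the acylation of picolyllithiums and the cyclisation of 2-pyridylmethyl β-alkoxyvinyl or ethynyl ketones to 2H-quinolizin-2-ones; C3 forms as a mixture and is corrected in step 6.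

Step 4
Reactants: 12 macrocyclic bis(3-methyl-3,4-dihydro-2H-quinolizin-2-one) diyne
Product: 13 perhydro diol (petrosin skeleton with both C2 carbonyls as CHOH; diastereomer mixture)
Conditions: H2 (4 atm), PtO2 (20 mol %), AcOH, 40 °C, 48 h
Reagents that add atoms: none
Why: Adams hydrogenation in acetic acid, where the anhydrobase is C-protonated to the pyridinium ketone, saturates the alkynes, both pyridinium rings and (through iminium tautomers) any vinylogous amide and also reduces the ketones; syn delivery of hydrogen to one face of each ring fixes C9 (H9 cis to H9a at this stage), the two halves react independently so heterochiral (meso-type) and homochiral pairing of C9/C9' is statistical, and all other centres are left for step 6.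

Step 5
Reactants: 13 perhydro diol
Product: 14 perhydro diketone (petrosin constitution; kinetic diastereomer mixture)
Conditions: Dess–Martin periodinane (3 equiv), CH2Cl2, 0 °C → rt; aq Na2S2O3/NaHCO3 work-up
Reagents that add atoms: none
Why: Dess–Martin oxidation of the two hindered secondary alcohols, with the tertiary amines protected as acetate salts by the liberated acetic acid; no stereocentre is set and the two carbinol centres are removed.

Step 6
Reactants: 14 perhydro diketone (diastereomer mixture)
Product: 15 petrosin A
Conditions: NaOMe (0.3 equiv), MeOH, 60 °C, 24 h; chromatography on basic Al2O3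
Reagents that add atoms: none
Why: Thermodynamic equilibration in which C1 and C3 epimerise through the enolates and C9a through reversible retro-Mannich/Mannich (or retro-aza-Michael) opening of the β-amino ketone while C9 stays fixed, so that each half settles, relative to its C9, into the trans-fused quinolizidinone with equatorial 9-alkyl, equatorial 3-methyl and axial 1-alkyl (the axial chain removes the 1,9-peri clash and costs little next to the carbonyl), and the heterochiral half of the material is the meso target, separated from the homochiral C2-symmetric diastereomer.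

## Compound list

1 | 3-bromo-2-methylpyridine | Cc1ncccc1Br | starting material
2 | (5-iodopent-1-yn-1-yl)trimethylsilane | C[Si](C)(C)C#CCCCI | starting material
3 | (3-bromopyridin-2-yl)methyllithium | [Li]Cc1ncccc1Br | intermediate
4 | 3-bromo-2-[6-(trimethylsilyl)hex-5-yn-1-yl]pyridine | C[Si](C)(C)C#CCCCCc1ncccc1Br | intermediate
5 | 3-bromo-2-(hex-5-yn-1-yl)pyridine | C#CCCCCc1ncccc1Br | intermediate
6 | linear dimer, 3-bromo-2-{6-[2-(hex-5-yn-1-yl)pyridin-3-yl]hex-5-yn-1-yl}pyridine | C#CCCCCc1ncccc1C#CCCCCc1ncccc1Br | intermediate
7 | macrocyclic bis-pyridine diyne (16-membered ring; no stereocentre) | c12cccnc1CCCCC#Cc1cccnc1CCCCC#C2 | intermediate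
8 | N-methoxy-N-methylmethacrylamide | CON(C)C(=O)C(C)=C | starting material
9 | dilithio macrocycle (both picolyl carbons lithiated) | c12cccnc1C([Li])CCCC#Cc1cccnc1C([Li])CCCC#C2 | intermediate
10 | bis(lithium hemiaminal) adduct of 9 and 8 | c12cccnc1C(C(O[Li])(N(C)OC)C(C)=C)CCCC#Cc1cccnc1C(C(O[Li])(N(C)OC)C(C)=C)CCCC#C2 | intermediate
11 | bis(isopropenyl ketone) macrocycle | c12cccnc1C(C(=O)C(C)=C)CCCC#Cc1cccnc1C(C(=O)C(C)=C)CCCC#C2 | intermediate
12 | macrocyclic bis(3-methyl-3,4-dihydro-2H-quinolizin-2-one) diyne; C9 of each unit joined through C≡C–(CH2)3 to C1 of the other; C3/C3' mixed, drawn without configuration | O=C1C(C)CN2C=CC=C3C2=C1CCCC#CC1=CC=CN2CC(C)C(=O)C(CCCC#C3)=C12 | intermediate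
13 | perhydro diol, diastereomer mixture (H9/H9a cis in each half; other centres and the pairing of the halves mixed; drawn without configuration because the mixture is carried on) | CC1CN2CCCC3CCCCCC4C(O)C(C)CN5CCCC(CCCCCC(C1O)C32)C45 | intermediate
14 | perhydro diketone, kinetic diastereomer mixture (drawn without configuration) | CC1CN2CCCC3CCCCCC4C(=O)C(C)CN5CCCC(CCCCCC(C1=O)C32)C45 | intermediate
15 | petrosin A, meso (1R,3R,9S,9aS,1'S,3'S,9'R,9a'R): in each half H1 cis to H9a, H9 trans to H9a, 3-methyl trans to the C1 chain | C[C@@H]1CN2CCC[C@@H]3CCCCC[C@@H]4C(=O)[C@@H](C)CN5CCC[C@@H](CCCCC[C@@H](C1=O)[C@H]32)[C@H]45 | target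

## Step count and risks

Total steps: 6. Longest linear sequence: 6 (1 → 4 → 7 → 12 → 13 → 14 → 15).

The three steps most likely to fail:

**Step 2, cyclodimerisation.** Cyclic trimer and open oligomers may dominate. The fallback sets out from 4 and comes back at 7 by stepwise assembly. One portion of 4 is desilylated (K2CO3, MeOH) to isolate 5. A second portion is converted by aromatic Finkelstein exchange (NaI, CuI, trans-N,N'-dimethylcyclohexane-1,2-diamine, dioxane, 110 °C) into 3-iodo-2-[6-(trimethylsilyl)hex-5-yn-1-yl]pyridine F1. F1 and 5 are coupled at 20 °C (PdCl2(PPh3)2, CuI, Et3N, THF), where only the aryl iodide reacts, to give the linear silyl-alkyne bromide dimer F2. F2 is then closed unimolecularly at high dilution under the step 2 conditions to give 7.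

**Step 3, double dearomative annulation.** The picolyllithium may add 1,4 instead of 1,2 to the unsaturated Weinreb amide, or the second annulation may stall. The fallback sets out from 7 and comes back at 11. The dilithio species 9 is added to methacrolein at −78 °C (reliable 1,2-addition to the aldehyde) to give the macrocyclic bis(allylic alcohol) F3. Oxidation of F3 with MnO2 (CH2Cl2) or Dess–Martin periodinane gives the bis(isopropenyl ketone) 11, which cyclises to 12 on warming as in the main route.

**Step 6, stereochemical convergence.** C9a may not invert under base, or the equilibrium may hold too little of the target arrangement. Even in the best case only the heterochiral half of the material can become 15, so about 15–25 % isolated yield is realistic. The fallback sets out from 14 (or from recovered isomers) and comes back at 15. It abandons enolate epimerisation of the closed rings and re-forms the C1–C9a bonds instead. AcOH/NaOAc buffer in aqueous MeOH at 60 °C opens the β-amino ketones by retro-Mannich reaction to the ring-opened bis(iminium enol) F4 (drawn with both halves open; not isolated). F4 re-closes by Mannich cyclisation, the enol attacking the iminium anti to the C9 chain, which gives the H9/H9a-trans relationship directly. This manifold also scrambles C9 through the enamine, so the C2-symmetric isomer can be recycled into the mixture.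

## Further compounds

F1 | step 2 | 3-iodo-2-[6-(trimethylsilyl)hex-5-yn-1-yl]pyridine | C[Si](C)(C)C#CCCCCc1ncccc1I
F2 | step 2 | linear silyl-alkyne bromide dimer, 3-bromo-2-{6-[2-(6-(trimethylsilyl)hex-5-yn-1-yl)pyridin-3-yl]hex-5-yn-1-yl}pyridine | C[Si](C)(C)C#CCCCCc1ncccc1C#CCCCCc1ncccc1Br
F3 | step 3 | macrocyclic bis(allylic alcohol), each picolyl carbon bearing CH(OH)C(CH3)=CH2 (diastereomer mixture) | c12cccnc1C(C(O)C(C)=C)CCCC#Cc1cccnc1C(C(O)C(C)=C)CCCC#C2
F4 | step 6 | ring-opened bis(iminium enol) of 14 (dication, both C1–C9a bonds cleaved) | CC1C[N+]2=CC(CCCCCC=C(O)C(C)C[N+]3=CC(CCCCCC=C1O)CCC3)CCC2
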